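**Retrosynthetic overview**
- The target is the formal head-to-tail hydrodimer of 6-vinyl-7-methoxy-2,2-dimethylchromene. The cut removes the C(sp3)–C(sp2) bond between C3 and C2 of the butene chain, together with one C–H bond of the methyl group.
- This leaves a benzylic radical (hydrogen atom transfer to the vinylchromene) and an (E)-alkenyl iodide held on a chiral nickel catalyst. That single step sets the only stereocentre and keeps the E alkene.
- Both partners come from one aldehyde, 7-methoxy-2,2-dimethylchromene-6-carbaldehyde, by one-carbon olefinations (Wittig and Takai–Utimoto).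
- The aldehyde comes from resorcinol and prenal by chromene annulation, O-methylation and C6 formylation.
- Ring order: the benzene ring is bought as resorcinol. The pyran ring is formed once, in step 1, and supplies both pyran rings of the target. No ring is formed later.

**Assumption:** the target centre is (S). The (3aR,3a'R,8aS,8a'S) bis(oxazoline) ligand is taken to give (S), by analogy with its use in alkenylation of 1-arylethyl radicals. If the first run shows the opposite sense, its commercial antipode is used with nothing else changed.

**Step 1**
Reactants: 1 resorcinol; 2 3-methylbut-2-enal (prenal)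
Product: 4 2,2-dimethyl-2H-chromen-7-ol, via ortho-quinone methide 3 (not isolated)
Conditions: ethylenediammonium diacetate (10 mol %), xylene, reflux, 1 in 1.5-fold excess
Reagents that add atoms: none
Why: Formal [3+3] chromene annulation, in which Knoevenagel-type condensation at C4 of resorcinol (para to one OH, least hindered) gives 3, which closes by oxa-6π electrocyclisation; no stereocentre is formed.

**Step 2**
Reactants: 4 2,2-dimethyl-2H-chromen-7-ol
Product: 5 7-methoxy-2,2-dimethyl-2H-chromene
Conditions: MeI, K2CO3, acetone, reflux
Reagents that add atoms: iodomethane CI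
Why: Williamson ether synthesis on the only acidic OH, under mild base that leaves the chromene alkene untouched.

**Step 3**
Reactants: 5 7-methoxy-2,2-dimethyl-2H-chromene
Product: 7 7-methoxy-2,2-dimethyl-2H-chromene-6-carbaldehyde, via aryl iminium chloride 6 (not isolated)
Conditions: POCl3 (1.2 equiv), DMF, 0 °C to 40 °C; then aq. NaOAc, rt
Reagents that add atoms: N,N-dimethylformamide CN(C)C=O; water O
Why: Vilsmeier–Haack formylation goes to C6, which is ortho to OMe and para to the ring oxygen, whereas C8 is flanked by two oxygens and C5 is meta to both, and the buffered work-up spares the acid-sensitive chromene alkene.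

**Step 4**
Reactants: 7 7-methoxy-2,2-dimethyl-2H-chromene-6-carbaldehyde (about 60 % of the stock)
Product: 8 6-ethenyl-7-methoxy-2,2-dimethyl-2H-chromene
Conditions: Ph3PCH3Br, KOt-Bu, THF, 0 °C to rt; Et3N-deactivated silica, stored cold with BHT
Reagents that add atoms: methyltriphenylphosphonium bromide C[P+](c1ccccc1)(c1ccccc1)c1ccccc1.[Br-]
Why: Wittig methylenation of a non-enolisable aryl aldehyde under basic conditions avoids the acid-triggered dimerisation of this electron-rich styrene.

**Step 5**
Reactants: 7 7-methoxy-2,2-dimethyl-2H-chromene-6-carbaldehyde (remaining stock)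
Product: 9 6-[(E)-2-iodoethenyl]-7-methoxy-2,2-dimethyl-2H-chromene
Conditions: CHI3 (2 equiv), CrCl2 (6 equiv), THF, 0 °C to rt, dark
Reagents that add atoms: iodoform IC(I)I
Why: Takai–Utimoto olefination, in which the gem-dichromium reagent adds to the aldehyde and eliminates to the E-iodoalkene (usually above 10:1 E/Z for aryl aldehydes) without touching the chromene alkene.

**Step 6 (key step)**
Reactants: 8 6-ethenyl-7-methoxy-2,2-dimethyl-2H-chromene (1.5 equiv); 9 6-[(E)-2-iodoethenyl]-7-methoxy-2,2-dimethyl-2H-chromene (1.0 equiv)
Product: 11 6-[(1E,3S)-3-(7-methoxy-2,2-dimethyl-2H-chromen-6-yl)but-1-en-1-yl]-7-methoxy-2,2-dimethyl-2H-chromene (CNP0212142.1), via benzylic radical 10 (not isolated)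
Conditions: Co(L1)Cl (10 mol %), NiBr2·DME (10 mol %), L2 (12 mol %), PhSiH2(Oi-Pr) (1.5 equiv), CsF (1.5 equiv), DMA/THF 1:1, 0 °C, argon, dark, stopped when 9 is consumed (L1 = N,N'-bis(3,5-di-tert-butylsalicylidene)-2,3-dimethylbutane-2,3-diaminate; L2 = (3aR,3a'R,8aS,8a'S)-2,2'-(cyclopropane-1,1-diyl)bis(3a,8a-dihydro-8H-indeno[1,2-d]oxazole))
Reagents that add atoms: none
Why: Proposed new method: a cobalt hydride made from Co(L1)Cl, the silane and fluoride passes a hydrogen atom to the unhindered terminal CH2 of 8 (metal-hydride hydrogen atom transfer, much faster than to the 1,2-disubstituted alkenes of 9, of 11 and of the chromene rings) and gives the planar benzylic radical 10, stored reversibly on divalent cobalt; the L2-bound alkenylnickel iodide formed from 9 captures 10, and reductive elimination from the resulting trivalent nickel forms the C(sp3)–C(sp2) bond with retention of the E geometry and sets the (S) centre under ligand control, because both faces of 10 reach the chiral nickel centre and one diastereomeric complex eliminates faster; monovalent nickel then adds 9 and is reduced by divalent cobalt, so both cycles close without outside oxidant or reductant; capture by nickel (about 10^6 to 10^7 M-1 s-1) should outrun addition of 10 to 8 (about 10^2 M-1 s-1), which would give racemic product; the closest known reaction types are the cobalt/nickel dual-catalysed branch-selective hydroarylation of terminal alkenes with iodoarenes and the nickel/bis(oxazoline) enantioconvergent reductive alkenylation of 1-arylethyl chlorides with (E)-2-bromostyrenes, which runs through the same radical and alkenylnickel pair.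

**Compound list**
1 | resorcinol (benzene-1,3-diol) | Oc1cccc(O)c1 | starting material
2 | 3-methylbut-2-enal (prenal) | CC(C)=CC=O | starting material
3 | (6Z)-3-hydroxy-6-(3-methylbut-2-en-1-ylidene)cyclohexa-2,4-dien-1-one (ortho-quinone methide, not isolated) | CC(C)=C/C=C1/C=CC(O)=CC1=O | intermediate
4 | 2,2-dimethyl-2H-chromen-7-ol | CC1(C)C=Cc2ccc(O)cc2O1 | intermediate
5 | 7-methoxy-2,2-dimethyl-2H-chromene | COc1ccc2C=CC(C)(C)Oc2c1 | intermediate
6 | N-[(7-methoxy-2,2-dimethyl-2H-chromen-6-yl)methylidene]-N-methylmethanaminium chloride (not isolated) | COc1cc2OC(C)(C)C=Cc2cc1C=[N+](C)C.[Cl-] | intermediate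
7 | 7-methoxy-2,2-dimethyl-2H-chromene-6-carbaldehyde | COc1cc2OC(C)(C)C=Cc2cc1C=O | intermediate
8 | 6-ethenyl-7-methoxy-2,2-dimethyl-2H-chromene | COc1cc2OC(C)(C)C=Cc2cc1C=C | intermediate
9 | 6-[(E)-2-iodoethenyl]-7-methoxy-2,2-dimethyl-2H-chromene | COc1cc2OC(C)(C)C=Cc2cc1/C=C/I | intermediate
10 | 1-(7-methoxy-2,2-dimethyl-2H-chromen-6-yl)ethyl radical (not isolated) | C[CH]c1cc2C=CC(C)(C)Oc2cc1OC | intermediate
11 | 6-[(1E,3S)-3-(7-methoxy-2,2-dimethyl-2H-chromen-6-yl)but-1-en-1-yl]-7-methoxy-2,2-dimethyl-2H-chromene | COc1cc2c(cc1/C=C/[C@H](C)c1cc3c(cc1OC)OC(C)(C)C=C3)C=CC(C)(C)O2 | target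

**Total step count:** 6. **Longest linear sequence:** 5 (steps 1, 2, 3, 4, 6 or steps 1, 2, 3, 5, 6).

**Steps most likely to fail**

**Step 6.**
- Risks: oxidation of the very electron-rich radical 10 to the cation, or its addition to 8; either would give racemic 11. A competing nickel hydride pathway may run with a different sense of induction. The cobalt hydride may remove iodine from 9 or isomerise 11.
- Fallback: it sets out from 7 and comes back at 11. The radical is made from a preformed racemic halide in a strongly reducing medium instead of from the alkene.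
- MeMgBr in THF at −78 °C gives racemic 1-(7-methoxy-2,2-dimethyl-2H-chromen-6-yl)ethan-1-ol F1.
- Neutral Appel chlorination (PPh3, CCl4, CH2Cl2, 0 °C) gives racemic 6-(1-chloroethyl)-7-methoxy-2,2-dimethyl-2H-chromene F2, which is labile and is used crude.
- Enantioconvergent reductive cross-electrophile coupling of this chloride with 9 (NiCl2·DME, L2, Mn powder, NaI, DMA, 0 °C) gives 11. It passes through the same benzylic radical and alkenylnickel pair.

**Step 1.**
- Risks: attack at C2 of resorcinol (giving the 5-hydroxy isomer) and double annulation, both of which lower the yield.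
- Fallback: it sets out from 1 and comes back at 5. The pyran ring is built by acylation instead of electrocyclisation.
- Resorcinol and 3-methylbut-2-enoic acid in MeSO3H/P2O5 at 70 °C undergo Friedel–Crafts acylation para to OH, then oxa-Michael closure. The product is 7-hydroxy-2,2-dimethylchroman-4-one F3.
- MeI and K2CO3 give 7-methoxy-2,2-dimethylchroman-4-one F4.
- NaBH4 in MeOH gives racemic 7-methoxy-2,2-dimethylchroman-4-ol F5.
- Brief warming with catalytic p-TsOH in toluene dehydrates this alcohol to 5. This costs two more steps but is regiochemically unambiguous.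

**Step 3.**
- Risks: attack of the chloroiminium reagent or of HCl on the nucleophilic C3=C4 alkene.
- Fallback: it sets out from 4 and comes back at 7. The aldehyde is introduced before methylation and under basic conditions.
- Magnesium-phenoxide-directed ortho-formylation (MgCl2, Et3N, paraformaldehyde, MeCN, reflux; Casnati–Skattebøl) at the less hindered ortho position gives 7-hydroxy-2,2-dimethyl-2H-chromene-6-carbaldehyde F6.
- MeI and K2CO3 in DMF convert this phenol to 7, with the step count unchanged.

**Further compounds**
F1 | step 6 | rac-1-(7-methoxy-2,2-dimethyl-2H-chromen-6-yl)ethan-1-ol | CC(O)c1cc2C=CC(C)(C)Oc2cc1OC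
F2 | step 6 | rac-6-(1-chloroethyl)-7-methoxy-2,2-dimethyl-2H-chromene | CC(Cl)c1cc2C=CC(C)(C)Oc2cc1OC
F3 | step 1 | 7-hydroxy-2,2-dimethylchroman-4-one | CC1(C)CC(=O)c2ccc(O)cc2O1
F4 | step 1 | 7-methoxy-2,2-dimethylchroman-4-one | COc1ccc2C(=O)CC(C)(C)Oc2c1
F5 | step 1 | rac-7-methoxy-2,2-dimethylchroman-4-ol | COc1ccc2C(O)CC(C)(C)Oc2c1
F6 | step 3 | 7-hydroxy-2,2-dimethyl-2H-chromene-6-carbaldehyde | CC1(C)C=Cc2cc(C=O)c(O)cc2O1
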